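The route rests on cutting two neighbouring bonds on the benzene ring (ring B) of the tetralin: the C7–CHO bond and the crowded C8–C3' bond to the pyranone ring. This ortho pair, flanked by the C6 oxygen, is the signature of an aryne σ-insertion, so a C7–C8 aryne is planned to insert into the C3'–CHO bond of 3-formylhispidin dimethyl ether and to create both bonds in one operation, the C6 methoxy group steering C3' to C8. The aryne precursor is (1R,4S)-1-isopropyl-5,6-dimethoxy-4-methyltetralin carrying a C7 triflate and a C8 trimethylsilyl group; its stereocentres are taken unchanged from (+)-menthone, onto which ring B is built by a Diels–Alder reaction.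

Key step: step 13

Numbering: tetralin C1 (isopropyl), C4 (methyl), C4a, C5–C8, C8a; ring A is the saturated ring, ring B the benzene ring; pyranone atoms are primed.
Assumption: the target defines no configuration for the hindered C8–C3' axis, so no axial control is planned and rotamers are treated as one compound.

Step 1
Reactants: 1 (+)-menthone
Product: 3 (3S,6R)-3-methyl-6-(propan-2-yl)cyclohex-1-en-1-yl trifluoromethanesulfonate, via lithium enolate 2 (not isolated)
Conditions: LiN(i-Pr)2 (1.1 equiv), THF, −78 °C; PhNTf2, −78 °C → rt; aq. NH4Cl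
Reagents that add atoms: N-phenylbis(trifluoromethanesulfonimide), O=S(=O)(N(c1ccccc1)S(=O)(=O)C(F)(F)F)C(F)(F)F
Why: Kinetic deprotonation by the bulky amide takes a methylene proton and leaves the isopropyl-bearing methine untouched, so that stereocentre is never enolised, and O-sulfonylation of the enolate (enol triflate formation) fixes the double bond on the methylene side.

Step 2
Reactants: 3 enol triflate
Product: 4 (3S,6R)-1-ethenyl-3-methyl-6-(propan-2-yl)cyclohex-1-ene
Conditions: Bu3SnCH=CH2, Pd(PPh3)4 (cat.), LiCl (3 equiv), THF, 65 °C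
Reagents that add atoms: tributyl(vinyl)stannane, C=C[Sn](CCCC)(CCCC)CCCC
Why: Stille coupling of an alkenyl triflate with a vinylstannane (oxidative addition to zerovalent palladium, chloride-assisted transmetalation, reductive elimination) should give the 1,3-diene without touching either stereocentre.

Step 3
Reactants: 4 diene, 5 vinylene carbonate
Product: 6 cyclic carbonate of (1R,4S)-1-isopropyl-4-methyl-1,2,3,4,4a,5,6,7-octahydronaphthalene-cis-5,6-diol (C8=C8a alkene; mixture at C4a, C5, C6)
Conditions: 5 (neat, excess), BHT (cat.), sealed tube, 170 °C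
Reagents that add atoms: none
Why: Thermal Diels–Alder cycloaddition of the s-cis 1-vinylcyclohexene with the symmetrical dienophile forms C4a–C5 and C6–C7 with no regiochemical question; the diene has no hydrogen placed for a sigmatropic shift, so C1 and C4 are unaffected, and the mixture at C4a, C5 and C6 is irrelevant because all three become sp2 in step 5.

Step 4
Reactants: 6 carbonate adduct
Product: 7 (1R,4S)-1-isopropyl-4-methyl-1,2,3,4,4a,5,6,7-octahydronaphthalene-cis-5,6-diol (mixture at C4a, C5, C6)
Conditions: K2CO3 (cat.), MeOH, rt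
Reagents that add atoms: none
Why: Base-catalysed transesterification of the cyclic carbonate with methanol should release the cis-diol and dimethyl carbonate.

Step 5
Reactants: 7 diol
Product: 9 (1R,4S)-1-isopropyl-4-methyltetralin-5,6-diol, via dione 8 (not isolated)
Conditions: DMSO, (CF3CO)2O, CH2Cl2, −78 °C; Et3N, −78 °C → rt, under N2
Reagents that add atoms: none
Why: Swern-type oxidation of both carbinols gives the 1,2-dione without C–C cleavage, and this dione is a tautomer of the catechol, so amine-promoted enolisation towards C4a and C7 should aromatise ring B.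

Step 6
Reactants: 9 catechol
Product: 10 (1R,4S)-1-isopropyl-5,6-dimethoxy-4-methyltetralin
Conditions: MeI, K2CO3, acetone, reflux, under N2
Reagents that add atoms: iodomethane, CI
Why: Williamson O-methylation of both phenols protects the air-sensitive catechol and installs the ether that later directs metalation and polarises the aryne.

Step 7
Reactants: 10 dimethoxytetralin
Product: 13 (1R,4S)-1-isopropyl-5,6-dimethoxy-4-methyltetralin-7-ol, via aryllithium 11 (not isolated), via arylboronate 12 (not isolated)
Conditions: n-BuLi, TMEDA, Et2O, 0 °C → rt; B(OMe)3, −78 °C → rt; AcOH, 30% aq. H2O2, 0 °C → rt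
Reagents that add atoms: hydrogen peroxide, OO; trimethyl borate, COB(OC)OC (its atoms stay only in 12)
Why: Directed ortho-metalation places lithium at C7, the only ring position ortho to an ether oxygen (the tertiary benzylic hydrogens are far less acidic kinetically), and borylation followed by oxidative 1,2-shift of aryl from boron to oxygen should give the phenol at the same carbon.

Step 8
Reactants: 13 phenol
Product: 14 (1R,4S)-8-bromo-1-isopropyl-5,6-dimethoxy-4-methyltetralin-7-ol
Conditions: NBS (1.0 equiv), i-Pr2NH (cat.), CH2Cl2, 0 °C, dark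
Reagents that add atoms: N-bromosuccinimide, O=C1CCC(=O)N1Br
Why: Electrophilic aromatic bromination can only occur at C8, the single unsubstituted carbon of ring B, which is ortho to the hydroxyl and para to the C5 methoxy group.

Step 9
Reactants: 14 bromophenol
Product: 17 (1R,4S)-1-isopropyl-5,6-dimethoxy-4-methyl-8-(trimethylsilyl)tetralin-7-yl trifluoromethanesulfonate, via silyl ether 15 (not isolated), via lithium phenoxide 16 (not isolated)
Conditions: (Me3Si)2NH, THF, 65 °C, then evaporation; n-BuLi, THF, −100 °C → −78 °C; Tf2O, −100 °C → −78 °C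
Reagents that add atoms: hexamethyldisilazane, C[Si](C)(C)N[Si](C)(C)C; trifluoromethanesulfonic anhydride, O=S(=O)(OS(=O)(=O)C(F)(F)F)C(F)(F)F
Why: O-silylation, bromine–lithium exchange at C8 followed at once by 1,3-O→C silyl migration (retro-Brook rearrangement) and O-triflation of the resulting phenoxide is the standard sequence to ortho-silylaryl triflates and fixes silicon at C8 and the leaving group at C7.

Step 10
Reactants: 18 4-hydroxy-6-methyl-2H-pyran-2-one, 19 3,4-dimethoxybenzaldehyde
Product: 22 6-[(E)-2-(3,4-dimethoxyphenyl)ethenyl]-4-hydroxy-2H-pyran-2-one (hispidin dimethyl ether), via dilithium dianion 20 (not isolated), via aldol adduct 21 (not isolated)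
Conditions: LiN(i-Pr)2 (2.4 equiv), THF, −78 °C; 19, −78 → 0 °C; AcOH; then p-TsOH·H2O (cat.), 1,4-dioxane, 90 °C
Reagents that add atoms: none
Why: Vinylogous aldol addition of the O,C-dianion, which reacts at its more basic exocyclic carbon, followed by acid-catalysed dehydration of the electron-rich benzylic carbinol should give the fully conjugated styryl group with the thermodynamically preferred E geometry.

Step 11
Reactants: 22 hispidin dimethyl ether
Product: 23 3-[(dimethylamino)methylidene]-6-[(E)-2-(3,4-dimethoxyphenyl)ethenyl]-2H-pyran-2,4(3H)-dione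
Conditions: Me2NCH(OMe)2, 1,4-dioxane, rt → 50 °C
Reagents that add atoms: N,N-dimethylformamide dimethyl acetal, COC(OC)N(C)C
Why: Aminomethylenation of the acidic C3'–H position, flanked by the lactone carbonyl and the enolic C4', by the amide acetal gives the push–pull enaminone, which carries the future formyl carbon at C3'.

Step 12
Reactants: 23 enaminone
Product: 24 6-[(E)-2-(3,4-dimethoxyphenyl)ethenyl]-4-hydroxy-2-oxo-2H-pyran-3-carbaldehyde (3-formylhispidin dimethyl ether)
Conditions: 2 M aq. HCl, THF, 50 °C
Reagents that add atoms: water, O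
Why: Acid hydrolysis of the vinylogous amide (addition of water, loss of dimethylamine) gives the hydroxymethylene compound, which tautomerises to the hydrogen-bonded 3-formyl-4-hydroxy form.

Step 13
Reactants: 17 silyl triflate, 24 3-formylhispidin dimethyl ether
Product: 28 tetra-O-methylheimiomycin B (pyranone hydroxyl free), via caesium enolate 25 (not isolated), via aryne 26 (not isolated), via caesium benzocyclobutenoxide 27 (not isolated)
Conditions: 24 (1.5 equiv), CsF (4 equiv), MeCN, rt; 17 added slowly, 60 °C; dilute aq. HCl work-up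
Reagents that add atoms: none
Why: Proposed new method: fluoride first turns 24 into enolate 25 and then attacks silicon of 17, triflate leaves and the C7–C8 aryne 26 results; 25 adds through C3' to C8, the aryl anion left at C7 attacks the neighbouring formyl carbon to give 27, and cleavage of the C3'–CH(O−) bond returns the aldehyde on C7 and expels a 4-oxidopyranone, a vinylogous carboxylate and hence an excellent carbanion leaving group. The closest known reaction type is the acyl-alkylation of arynes (insertion into the C–C bond of β-keto esters and 1,3-diketones), together with C3-arylation of 4-hydroxy-2-pyranone-type enolates by arynes; new here is the transfer of a formyl group from a fully substituted tricarbonyl carbon. No ring is closed in the product: the four-membered ring of 27 forms by 4-exo-trig addition to the aldehyde and opens again, and no stereocentre is created. The step needs attack at C8 and not at C7, which the inductively withdrawing C6 methoxy group should secure by placing the developing negative charge on the carbon next to it, against the steric pressure of the peri C1 substituent. It also needs C- over O-arylation and capture of the aryne by the enolate instead of by the styrene or the pyranone diene, which the soft caesium enolate in MeCN, held in excess by slow release of the aryne, is meant to ensure.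

Step 14
Reactants: 28 tetramethyl ether
Product: 29 heimiomycin B
Conditions: BBr3 (excess), CH2Cl2, −78 → 0 °C; H2O quench
Reagents that add atoms: none
Why: Lewis acid-mediated cleavage of the four aryl methyl ethers (the C6 ether assisted by chelation to the ortho aldehyde) should free both catechols, while aldehyde, lactone, E-alkene and the two benzylic stereocentres are not attacked at low temperature.

Compound list
1 | (+)-menthone, (2R,5S)-5-methyl-2-(propan-2-yl)cyclohexan-1-one | CC(C)[C@H]1CC[C@H](C)CC1=O | starting material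
2 | lithium (3S,6R)-3-methyl-6-(propan-2-yl)cyclohex-1-en-1-olate | CC(C)[C@H]1CC[C@H](C)C=C1[O-].[Li+] | intermediate (not isolated)
3 | (3S,6R)-3-methyl-6-(propan-2-yl)cyclohex-1-en-1-yl trifluoromethanesulfonate | CC(C)[C@H]1CC[C@H](C)C=C1OS(=O)(=O)C(F)(F)F | intermediate
4 | (3S,6R)-1-ethenyl-3-methyl-6-(propan-2-yl)cyclohex-1-ene | CC(C)[C@H]1CC[C@H](C)C=C1C=C | intermediate
5 | vinylene carbonate (1,3-dioxol-2-one) | O=C1OC=CO1 | starting material
6 | cyclic carbonate of (1R,4S)-1-isopropyl-4-methyl-1,2,3,4,4a,5,6,7-octahydronaphthalene-cis-5,6-diol, mixture at C4a/C5/C6 | CC(C)[C@H]1CC[C@H](C)C2C3OC(=O)OC3CC=C12 | intermediate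
7 | (1R,4S)-1-isopropyl-4-methyl-1,2,3,4,4a,5,6,7-octahydronaphthalene-cis-5,6-diol, mixture at C4a/C5/C6 | CC(C)[C@H]1CC[C@H](C)C2C(O)C(O)CC=C12 | intermediate
8 | (1R,4S)-1-isopropyl-4-methyl-1,2,3,4,4a,7-hexahydronaphthalene-5,6-dione, mixture at C4a | CC(C)[C@H]1CC[C@H](C)C2C(=O)C(=O)CC=C12 | intermediate (not isolated)
9 | (1R,4S)-1-isopropyl-4-methyltetralin-5,6-diol | CC(C)[C@H]1CC[C@H](C)c2c(O)c(O)ccc21 | intermediate
10 | (1R,4S)-1-isopropyl-5,6-dimethoxy-4-methyltetralin | CC(C)[C@H]1CC[C@H](C)c2c(OC)c(OC)ccc21 | intermediate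
11 | 7-lithio derivative of 10 | CC(C)[C@H]1CC[C@H](C)c2c(OC)c(OC)c([Li])cc21 | intermediate (not isolated)
12 | 7-(dimethoxyboryl) derivative of 10 | CC(C)[C@H]1CC[C@H](C)c2c(OC)c(OC)c(B(OC)OC)cc21 | intermediate (not isolated)
13 | (1R,4S)-1-isopropyl-5,6-dimethoxy-4-methyltetralin-7-ol | CC(C)[C@H]1CC[C@H](C)c2c(OC)c(OC)c(O)cc21 | intermediate
14 | (1R,4S)-8-bromo-1-isopropyl-5,6-dimethoxy-4-methyltetralin-7-ol | CC(C)[C@H]1CC[C@H](C)c2c(OC)c(OC)c(O)c(Br)c21 | intermediate
15 | trimethylsilyl ether of 14 | CC(C)[C@H]1CC[C@H](C)c2c(OC)c(OC)c(O[Si](C)(C)C)c(Br)c21 | intermediate (not isolated)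
16 | lithium (1R,4S)-1-isopropyl-5,6-dimethoxy-4-methyl-8-(trimethylsilyl)tetralin-7-olate | CC(C)[C@H]1CC[C@H](C)c2c(OC)c(OC)c([O-])c([Si](C)(C)C)c21.[Li+] | intermediate (not isolated)
17 | (1R,4S)-1-isopropyl-5,6-dimethoxy-4-methyl-8-(trimethylsilyl)tetralin-7-yl trifluoromethanesulfonate | CC(C)[C@H]1CC[C@H](C)c2c(OC)c(OC)c(OS(=O)(=O)C(F)(F)F)c([Si](C)(C)C)c21 | intermediate
18 | 4-hydroxy-6-methyl-2H-pyran-2-one | Cc1cc(O)cc(=O)o1 | starting material
19 | 3,4-dimethoxybenzaldehyde | COc1ccc(C=O)cc1OC | starting material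
20 | dilithium O,C-dianion of 18 (oxide at C4, carbanion at the C6 methyl) | [Li+].[Li+].[CH2-]c1cc([O-])cc(=O)o1 | intermediate (not isolated)
21 | 6-[2-(3,4-dimethoxyphenyl)-2-hydroxyethyl]-4-hydroxy-2H-pyran-2-one, racemic | O=c1cc(O)cc(CC(O)c2ccc(OC)c(OC)c2)o1 | intermediate (not isolated)
22 | 6-[(E)-2-(3,4-dimethoxyphenyl)ethenyl]-4-hydroxy-2H-pyran-2-one | O=c1cc(O)cc(/C=C/c2ccc(OC)c(OC)c2)o1 | intermediate
23 | 3-[(dimethylamino)methylidene]-6-[(E)-2-(3,4-dimethoxyphenyl)ethenyl]-2H-pyran-2,4(3H)-dione, enamine geometry open | CN(C)C=C1C(=O)C=C(/C=C/c2ccc(OC)c(OC)c2)OC1=O | intermediate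
24 | 6-[(E)-2-(3,4-dimethoxyphenyl)ethenyl]-4-hydroxy-2-oxo-2H-pyran-3-carbaldehyde | O=Cc1c(O)cc(/C=C/c2ccc(OC)c(OC)c2)oc1=O | intermediate
25 | caesium enolate of 24 | [Cs+].O=Cc1c([O-])cc(/C=C/c2ccc(OC)c(OC)c2)oc1=O | intermediate (not isolated)
26 | (1R,4S)-7,8-didehydro-1-isopropyl-5,6-dimethoxy-4-methyltetralin (C7–C8 aryne) | CC(C)[C@H]1CC[C@H](C)C2=C1C#CC(OC)=C2OC | intermediate (not isolated)
27 | caesium benzocyclobutenoxide: cyclobutene fused at C7–C8, alkoxide carbon on C7, spiro carbon C3' of the pyran-2,4-dione on C8, new centres open | CC(C)[C@H]1CC[C@H](C)c2c(OC)c(OC)c3C([O-])C4(C(=O)C=C(/C=C/c5ccc(OC)c(OC)c5)OC4=O)c3c21.[Cs+] | intermediate (not isolated)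
28 | tetra-O-methylheimiomycin B: (1R,4S)-8-{6-[(E)-2-(3,4-dimethoxyphenyl)ethenyl]-4-hydroxy-2-oxo-2H-pyran-3-yl}-1-isopropyl-5,6-dimethoxy-4-methyltetralin-7-carbaldehyde | CC(C)[C@H]1CC[C@H](C)c2c(OC)c(OC)c(C=O)c(-c3c(O)cc(/C=C/c4ccc(OC)c(OC)c4)oc3=O)c21 | intermediate
29 | heimiomycin B | CC(C)[C@H]1CC[C@H](C)c2c(O)c(O)c(C=O)c(-c3c(O)cc(/C=C/c4ccc(O)c(O)c4)oc3=O)c21 | target

Total step count: 14.
Longest linear sequence: 11 steps (steps 1–9, 13 and 14); the pyranone branch (steps 10–12) joins at step 13.

Steps most likely to fail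

1. Step 13 (the new method). What may go wrong:
- O-arylation of the ambident enolate instead of C-arylation.
- Attack at C7 instead of C8 under the steric pressure of the peri carbon.
- Protonation of the aryl anion before it reaches the formyl group.
- Loss of aryne to cycloaddition with the styrene or the pyranone diene.

Fallback by known chemistry, setting out from 10 and 22 and returning at 28: 10 is lithiated at C7 as in step 7 and quenched with DMF to give (1R,4S)-1-isopropyl-5,6-dimethoxy-4-methyltetralin-7-carbaldehyde F1. Bromination (Br2, NaOAc, AcOH) at C8, the only free ring position, gives the 8-bromo-7-carbaldehyde F2. Miyaura borylation (B2pin2, PdCl2(dppf), KOAc, 1,4-dioxane, 90 °C) gives the C8 pinacol boronate F3. In parallel 22 is brominated at C3' (NBS, MeCN, 0 °C) to 3-bromo-6-[(E)-2-(3,4-dimethoxyphenyl)ethenyl]-4-hydroxy-2H-pyran-2-one F4, and its hydroxyl is capped (MeOCH2Cl, i-Pr2NEt, CH2Cl2) to give the 4-methoxymethyl ether F5. Suzuki–Miyaura coupling of F3 with F5 (Pd(OAc)2, SPhos, K3PO4, toluene–water, 90 °C) gives the 4'-O-methoxymethyl ether of 28 F6. Aqueous HCl in THF removes the acetal and returns 28.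

2. Step 9. What may go wrong: after bromine–lithium exchange the silyl group may migrate only slowly into the crowded C8 position next to the peri carbon, so that the aryllithium is protonated or butylated and silicon is lost.

Fallback, setting out from 13 and returning at 17, using directed metalation instead of halogen exchange: 13 and isopropyl isocyanate (Et3N cat., CH2Cl2) give the N-isopropylcarbamate of 13 F7. In situ N-silylation (t-BuMe2SiOTf, TMEDA), ortho-lithiation at C8 (n-BuLi, TMEDA, Et2O, −78 °C), Me3SiCl quench and acidic work-up give the 8-trimethylsilyl carbamate F8. Et2NH and DBU in MeCN cleave the carbamate to (1R,4S)-1-isopropyl-5,6-dimethoxy-4-methyl-8-(trimethylsilyl)tetralin-7-ol F9. PhNTf2 with DBU then gives 17.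

3. Step 5. What may go wrong: cleavage of the diol C–C bond, or electrophilic sulfenylation of the freshly formed electron-rich catechol by excess activated DMSO.

Fallback, setting out from 7 and returning at 9, by deliberate over-oxidation and reduction: 7 is heated with excess IBX in DMSO at 60 °C, which oxidises the diol to the dione and the derived catechol on to the ortho-quinone (1R,4S)-1-isopropyl-4-methyltetralin-5,6-dione F10. Aqueous Na2S2O4 reduces F10 at once to 9.

Further compounds
F1 | step 13 | (1R,4S)-1-isopropyl-5,6-dimethoxy-4-methyltetralin-7-carbaldehyde | CC(C)[C@H]1CC[C@H](C)c2c(OC)c(OC)c(C=O)cc21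
F2 | step 13 | (1R,4S)-8-bromo-1-isopropyl-5,6-dimethoxy-4-methyltetralin-7-carbaldehyde | CC(C)[C@H]1CC[C@H](C)c2c(OC)c(OC)c(C=O)c(Br)c21
F3 | step 13 | (1R,4S)-1-isopropyl-5,6-dimethoxy-4-methyl-8-(4,4,5,5-tetramethyl-1,3,2-dioxaborolan-2-yl)tetralin-7-carbaldehyde | CC(C)[C@H]1CC[C@H](C)c2c(OC)c(OC)c(C=O)c(B3OC(C)(C)C(C)(C)O3)c21
F4 | step 13 | 3-bromo-6-[(E)-2-(3,4-dimethoxyphenyl)ethenyl]-4-hydroxy-2H-pyran-2-one | O=c1oc(/C=C/c2ccc(OC)c(OC)c2)cc(O)c1Br
F5 | step 13 | 3-bromo-6-[(E)-2-(3,4-dimethoxyphenyl)ethenyl]-4-(methoxymethoxy)-2H-pyran-2-one | COCOc1cc(/C=C/c2ccc(OC)c(OC)c2)oc(=O)c1Br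
F6 | step 13 | 4'-O-methoxymethyl ether of 28 | CC(C)[C@H]1CC[C@H](C)c2c(OC)c(OC)c(C=O)c(-c3c(OCOC)cc(/C=C/c4ccc(OC)c(OC)c4)oc3=O)c21
F7 | step 9 | (1R,4S)-1-isopropyl-5,6-dimethoxy-4-methyltetralin-7-yl N-isopropylcarbamate | CC(C)[C@H]1CC[C@H](C)c2c(OC)c(OC)c(OC(=O)NC(C)C)cc21
F8 | step 9 | (1R,4S)-1-isopropyl-5,6-dimethoxy-4-methyl-8-(trimethylsilyl)tetralin-7-yl N-isopropylcarbamate | CC(C)[C@H]1CC[C@H](C)c2c(OC)c(OC)c(OC(=O)NC(C)C)c([Si](C)(C)C)c21
F9 | step 9 | (1R,4S)-1-isopropyl-5,6-dimethoxy-4-methyl-8-(trimethylsilyl)tetralin-7-ol | CC(C)[C@H]1CC[C@H](C)c2c(OC)c(OC)c(O)c([Si](C)(C)C)c21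
F10 | step 5 | (1R,4S)-1-isopropyl-4-methyltetralin-5,6-dione (ortho-quinone) | CC(C)[C@H]1CC[C@H](C)C2=C1C=CC(=O)C2=O
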